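**Plan**
- Retrosynthetic cuts, in order: the C6–O acyl bond (side-chain acid 30) and the silyl ethers; the lactone bond C12–O8 (from a C8/C12 2-methylene-1,4-diol); the ring bond C6–C7 by a retro-[2,3]-Wittig shift to the thirteen-membered C6–O–C13 ether 21; the ether bond O6–C13; then C4=C5 (olefination), C3–C4 (phosphonate alkylation), C11–C13 (Stille) and C7–C8 (acetylide addition).
- Enabling feature: in the ten-membered carbocycle C1–C10 the C6 carbinol is allylic to C4=C5 and adjacent to C7, which carries the C11=C13 methylene. This homoallylic alcohol is the retron of a [2,3]-shift of a C6–O–C13 allyl ether whose C6–H is acidified through the C4=C5–C15 ester.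
- Forward order: chain C12–C11–C7–C8…C3 from (S)-citronellal and a propargyl ether, then C4–C6; thirteen-membered ether ring by O-alkylation (step 13); ten-membered carbocycle by ring contraction (step 14); γ-lactone last (step 22), after the side chain is attached.
- Stereochemistry: C10 from (S)-citronellal; C8 from catalyst-controlled transfer hydrogenation; C6 and C7 in the ring contraction (geometry of C7=C11, allylic strain from C8); olefin geometries from trans-hydroalumination/iodination, the olefination and a stereoretentive carbonylation.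

Key step: step 14

Assumption: compounds 2, 15 and 17 are taken as purchasable reagents.
Numbering: germacrane numbering (ring C1–C10, C11–C13 on C7, C14 on C10, C15 on C4) is used for all intermediates; the CIP label of C7 changes with the groups on O6 and O8 although its geometry does not.

**Step 1**
Reactants: 1 (S)-citronellal; 2 tert-butyldimethyl(prop-2-yn-1-yloxy)silane
Product: 4 (6S)-1-(tert-butyldimethylsilyloxy)-6,10-dimethylundec-9-en-2-yn-4-ol as both C8 epimers, via lithium acetylide 3 (not isolated)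
Conditions: n-BuLi, THF, −78 °C; then 1, −78 → 0 °C; H2O quench
Reagents that add atoms: none
Why: 1,2-Addition of a lithium acetylide to an aliphatic aldehyde is a standard alkynylation, and the C8 carbinol may form as both epimers because step 2 removes the centre.

**Step 2**
Reactants: 4 propargylic alcohol (C8 epimers)
Product: 5 (6S)-1-(tert-butyldimethylsilyloxy)-6,10-dimethylundec-9-en-2-yn-4-one
Conditions: Dess–Martin periodinane, CH2Cl2, 0 °C → rt
Reagents that add atoms: none
Why: Dess–Martin oxidation converts a secondary propargylic alcohol into the ynone without touching the silyl ether or the trisubstituted alkene.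

**Step 3**
Reactants: 5 ynone
Product: 6 (4R,6S)-1-(tert-butyldimethylsilyloxy)-6,10-dimethylundec-9-en-2-yn-4-ol (8R,10S)
Conditions: RuCl[(R,R)-TsDPEN](p-cymene) (2 mol %), i-PrOH, rt
Reagents that add atoms: none
Why: Noyori asymmetric transfer hydrogenation of alkynyl ketones is strongly enantioface-selective, the alkynyl group taking the place of the aryl group of the standard model, so the (R,R)-ligand should give the (R)-carbinol at C8 under catalyst control irrespective of the remote C10 centre.

**Step 4**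
Reactants: 6 (R)-propargylic alcohol
Product: 8 (2Z,4R,6S)-1-(tert-butyldimethylsilyloxy)-2-iodo-6,10-dimethylundeca-2,9-dien-4-ol (iodine on C11, cis to C8), via alkenylalanate 7 (not isolated)
Conditions: NaAlH2(OCH2CH2OMe)2, THF, 0 °C → rt; then N-iodosuccinimide, −78 → 0 °C
Reagents that add atoms: N-iodosuccinimide, O=C1CCC(=O)N1I
Why: Hydroxyl-directed trans-hydroalumination of a propargylic alcohol places aluminium on the distal carbon C11 and hydrogen on C7, and iodinolysis with retention should give the (Z)-iodoalkene whose iodine, the later C13 position, is cis to C8, while the isolated trisubstituted alkene is inert to the aluminate.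

**Step 5**
Reactants: 8 iodo allylic alcohol
Product: 9 tert-butyl{[(2Z,4R,6S)-2-iodo-6,10-dimethyl-4-(triethylsilyloxy)undeca-2,9-dien-1-yl]oxy}dimethylsilane
Conditions: Et3SiCl, imidazole, CH2Cl2, 0 °C
Reagents that add atoms: chlorotriethylsilane, CC[Si](Cl)(CC)CC
Why: Silylation of a secondary allylic alcohol with a silyl chloride and imidazole is routine and masks O8 for the base-mediated steps ahead.

**Step 6**
Reactants: 9 triethylsilyl ether
Product: 11 (4S,6R,7Z)-9-(tert-butyldimethylsilyloxy)-8-iodo-4-methyl-6-(triethylsilyloxy)non-7-en-1-ol (C3 alcohol), via aldehyde 10 (not isolated)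
Conditions: O3, CH2Cl2/MeOH, −78 °C (Sudan red 7B end point); then NaBH4, −78 → 0 °C
Reagents that add atoms: ozone, [O-][O+]=O
Why: In this ozonolysis with reductive work-up, ozone should attack the electron-rich isopropylidene alkene much faster than the iodoalkene that is deactivated by iodine and two allylic oxygens, and borohydride in the same flask reduces the C3 aldehyde to the alcohol.

**Step 7**
Reactants: 11 primary alcohol
Product: 12 tert-butyl{[(2Z,4R,6S)-2,9-diiodo-6-methyl-4-(triethylsilyloxy)non-2-en-1-yl]oxy}dimethylsilane (C3 iodide)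
Conditions: I2, PPh3, imidazole, CH2Cl2, 0 °C
Reagents that add atoms: iodine, II
Why: The Appel-type iodination converts a primary alcohol into the iodide under buffered conditions that silyl ethers and the alkenyl iodide tolerate.

**Step 8**
Reactants: 12 primary iodide; 13 trimethyl phosphonoacetate
Product: 14 methyl (6S,8R,9Z)-11-(tert-butyldimethylsilyloxy)-2-(dimethoxyphosphoryl)-10-iodo-6-methyl-8-(triethylsilyloxy)undec-9-enoate (both C4 epimers)
Conditions: 13 (excess), NaH, DMF, 0 °C; then 12, 50 °C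
Reagents that add atoms: none
Why: C-Alkylation of the phosphonoacetate carbanion with a primary alkyl iodide is a standard route to α-substituted phosphonoacetates, excess phosphonate suppresses double alkylation, and the new centre at C4 is lost in step 9.

**Step 9**
Reactants: 14 phosphonate; 15 2-[(4-methoxybenzyl)oxy]acetaldehyde
Product: 16 methyl (2E)-2-[(4S,6R,7Z)-9-(tert-butyldimethylsilyloxy)-8-iodo-4-methyl-6-(triethylsilyloxy)non-7-en-1-yl]-4-[(4-methoxybenzyl)oxy]but-2-enoate
Conditions: NaH, THF, 0 °C; then 15, 0 °C → rt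
Reagents that add atoms: none
Why: The Horner–Wadsworth–Emmons olefination of α-alkyl phosphonoacetates favours the trisubstituted (E)-enoate with the ester trans to the C6 carbon, which is the C4=C5 geometry of the target, and any minor isomer should be separable.

**Step 10**
Reactants: 16 iodo enoate; 17 (tributylstannyl)methanol
Product: 18 methyl (2E)-2-[(4S,6R,7E)-9-(tert-butyldimethylsilyloxy)-8-(hydroxymethyl)-4-methyl-6-(triethylsilyloxy)non-7-en-1-yl]-4-[(4-methoxybenzyl)oxy]but-2-enoate (C13 hydroxymethyl cis to C8)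
Conditions: 17, Pd(PPh3)4 (10 mol %), 1,4-dioxane, 90 °C
Reagents that add atoms: none
Why: Stille coupling of alkenyl iodides with the hydroxymethylstannane transfers the hydroxymethyl group selectively and with retention of olefin geometry, so C13 should end up cis to C8.

**Step 11**
Reactants: 18 allylic alcohol
Product: 19 methyl (2E)-2-[(4S,6R,7Z)-8-(bromomethyl)-9-(tert-butyldimethylsilyloxy)-4-methyl-6-(triethylsilyloxy)non-7-en-1-yl]-4-[(4-methoxybenzyl)oxy]but-2-enoate
Conditions: CBr4, PPh3, CH2Cl2, 0 °C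
Reagents that add atoms: carbon tetrabromide, BrC(Br)(Br)Br
Why: Appel bromination turns the primary allylic alcohol into the bromide under neutral conditions without allylic transposition or silyl loss.

**Step 12**
Reactants: 19 allylic bromide
Product: 20 methyl (2E)-2-[(4S,6R,7Z)-8-(bromomethyl)-9-(tert-butyldimethylsilyloxy)-4-methyl-6-(triethylsilyloxy)non-7-en-1-yl]-4-hydroxybut-2-enoate
Conditions: DDQ, CH2Cl2/pH 7 buffer, 0 °C
Reagents that add atoms: none
Why: DDQ cleaves the p-methoxybenzyl ether oxidatively (benzylic hydride abstraction, then hydrolysis of the oxocarbenium ion) and should leave the silyl ethers, the enoate and the allylic bromide intact.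

**Step 13**
Reactants: 20 hydroxy allylic bromide
Product: 21 methyl (3E,8S,10R,11E)-12-[(tert-butyldimethylsilyloxy)methyl]-8-methyl-10-(triethylsilyloxy)-1-oxacyclotrideca-3,11-diene-4-carboxylate (thirteen-membered C6–O–C13 ether; C13 cis to C8, C3 cis to C6)
Conditions: NaH, n-Bu4NI (cat.), THF, 0.002 M, slow addition, rt → 45 °C
Reagents that add atoms: none
Why: Intramolecular Williamson etherification of an ω-hydroxy allylic halide at high dilution is an established exo-tet closure of macrocyclic allylic ethers, the primary SN2 site at C13 is unhindered, and using O6 as the nucleophile keeps the alkoxide away from any silyl group that could migrate.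

**Step 14**
Reactants: 21 thirteen-membered allylic ether enoate
Product: 23 methyl (1E,3R,4R,5R,7S)-4-[3-(tert-butyldimethylsilyloxy)prop-1-en-2-yl]-3-hydroxy-7-methyl-5-(triethylsilyloxy)cyclodec-1-ene-1-carboxylate (germacrane numbering 6R,7R,8R,10S; free 6-OH, C11=C13 methylene), via lithium dienolate 22 (not isolated)
Conditions: LiN(i-Pr)2, THF/DMPU, −78 → −30 °C; AcOH quench at −78 °C
Reagents that add atoms: none
Why: Proposed new method: LiN(i-Pr)2 should remove the γ-proton at C6 of the enoate (the only C–H acidified by the C15 ester, C13–H being beyond an amide base), and the oxygen-bearing γ-carbon of the resulting lithium dienolate should bond to C7 through a five-membered envelope transition state while O–C13 breaks and C11=C13 forms, a six-electron [2,3]-sigmatropic shift that ends in the C6 alkoxide with the C4=C5 enoate restored. The closest known reactions are the [2,3]-Wittig ring contraction of thirteen-membered bis-allylic or allylic propargylic ethers to cyclodecenols and the ester dienolate [2,3]-Wittig rearrangement of α-allyloxy β,γ-unsaturated esters; what is new is a vinylogously stabilised carbanion reacting at its γ-terminus inside a ring. The ten-membered carbocycle closes by transannular C6–C7 bond formation within the thirteen-membered ether, that is by contraction with the O–C13 bond as the one given up, so no end-to-end medium-ring closure is involved. The C6/C7 relationship (H6 and H7 cis) should follow from the geometry of C7=C11, where C13 is cis to C8, the arrangement that gives syn products in [2,3]-Wittig shifts of vinyl-type carbanions. The absolute sense should follow from C8: its hydrogen eclipses C7=C11 to avoid allylic 1,3-strain with C13, and C6 adds to the face of C7 anti to the C8–O bond, which is the 7,8-relationship of the trans-fused lactone. The step needs the [2,3] path to win over the [1,2] shift and over a Claisen-type [3,3] shift through C5 and needs the C4=C5 geometry to survive; low temperature, the lithium counter-ion, the small dienolate coefficient at C5 and the ring-imposed barrier to rotation about C4–C5 are what is relied on.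

**Step 15**
Reactants: 23 hydroxy ester
Product: 24 (4E,6R,7R,8R,10S)-12-(tert-butyldimethylsilyloxy)-8-(triethylsilyloxy)germacra-4,11(13)-diene-6,15-diol
Conditions: i-Bu2AlH, CH2Cl2, −78 °C
Reagents that add atoms: none
Why: i-Bu2AlH reduces α,β-unsaturated esters in 1,2-fashion to allylic alcohols at low temperature, and nothing else in the molecule is reducible.

**Step 16**
Reactants: 24 diol
Product: 25 (4E,6R,7R,8R,10S)-12-(tert-butyldimethylsilyloxy)-15-(tert-butyldiphenylsilyloxy)-8-(triethylsilyloxy)germacra-4,11(13)-dien-6-ol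
Conditions: t-BuPh2SiCl, imidazole, CH2Cl2, 0 °C
Reagents that add atoms: tert-butyl(chloro)diphenylsilane, CC(C)(C)[Si](Cl)(c1ccccc1)c1ccccc1
Why: The bulky silyl chloride should discriminate the primary allylic C15 hydroxyl from the hindered secondary C6 hydroxyl in a selective silylation.

**Step 17**
Reactants: 26 but-2-yne-1,4-diol
Product: 28 (Z)-2-iodobut-2-ene-1,4-diol, via alkenylalanate 27 (not isolated)
Conditions: NaAlH2(OCH2CH2OMe)2, THF, 0 °C → rt; then I2, −78 °C
Reagents that add atoms: iodine, II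
Why: Hydroxyl-directed trans-hydroalumination of the butynediol followed by iodinolysis with retention is the standard entry to the (Z)-iodoalkene, in which iodine is cis to the C4 hydroxymethyl group.

**Step 18**
Reactants: 28 iodo diol
Product: 29 (Z)-1,4-bis(tert-butyldiphenylsilyloxy)-2-iodobut-2-ene
Conditions: t-BuPh2SiCl, imidazole, DMF, rt
Reagents that add atoms: tert-butyl(chloro)diphenylsilane, CC(C)(C)[Si](Cl)(c1ccccc1)c1ccccc1
Why: Exhaustive silylation of the two primary alcohols blocks lactonisation of the later (Z)-acid and gives ethers that should outlast the acid treatment of step 21.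

**Step 19**
Reactants: 29 bis-silylated alkenyl iodide
Product: 30 (Z)-4-(tert-butyldiphenylsilyloxy)-2-[(tert-butyldiphenylsilyloxy)methyl]but-2-enoic acid
Conditions: Pd(OAc)2 (5 mol %), PPh3, CO (1 atm), H2O, Et3N, DMF, 60 °C
Reagents that add atoms: carbon monoxide, [C-]#[O+]; water, O
Why: Palladium-catalysed hydroxycarbonylation of alkenyl iodides (oxidative addition, CO insertion, hydrolysis of the acylpalladium species) proceeds with retention, so the carboxyl group should be cis to the C4′ silyloxymethyl group as the (Z)-side chain requires.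

**Step 20**
Reactants: 25 C6 alcohol; 30 side-chain acid
Product: 32 (4E,6R,7R,8R,10S)-12-(tert-butyldimethylsilyloxy)-15-(tert-butyldiphenylsilyloxy)-8-(triethylsilyloxy)germacra-4,11(13)-dien-6-yl (Z)-4-(tert-butyldiphenylsilyloxy)-2-[(tert-butyldiphenylsilyloxy)methyl]but-2-enoate, via mixed anhydride 31 (not isolated)
Conditions: 30, 2,4,6-Cl3C6H2COCl, Et3N, toluene, rt; then 25, toluene, 80 °C
Reagents that add atoms: none
Why: Yamaguchi esterification through the mixed 2,4,6-trichlorobenzoic anhydride, run hot without a nucleophilic pyridine catalyst as is usual for angelate-type acids, should acylate the C6 hydroxyl without Z-to-E isomerisation of the acid and touches no stereocentre.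

**Step 21**
Reactants: 32 fully silylated ester
Product: 33 (4E,6R,7S,8R,10S)-15-(tert-butyldiphenylsilyloxy)-8,12-dihydroxygermacra-4,11(13)-dien-6-yl (Z)-4-(tert-butyldiphenylsilyloxy)-2-[(tert-butyldiphenylsilyloxy)methyl]but-2-enoate
Conditions: camphorsulfonic acid (cat.), MeOH/CH2Cl2, 0 °C
Reagents that add atoms: none
Why: Acid-catalysed methanolysis removes the secondary triethylsilyl ether and the primary allylic tert-butyldimethylsilyl ether much faster than primary tert-butyldiphenylsilyl ethers, so O8 and O12 should be freed selectively.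

**Step 22**
Reactants: 33 8,12-diol
Product: 36 (4E,6R,7S,8R,10S)-15-(tert-butyldiphenylsilyloxy)-6-{(Z)-4-(tert-butyldiphenylsilyloxy)-2-[(tert-butyldiphenylsilyloxy)methyl]but-2-enoyloxy}germacra-4,11(13)-dien-12,8-olide, via hydroxy enal 34 (not isolated), via lactol 35 (not isolated)
Conditions: MnO2 (excess), CH2Cl2, rt
Reagents that add atoms: none
Why: In this established oxidative lactonisation of 2-methylene-1,4-diols, MnO2 oxidises only the allylic C12 alcohol to the enal, the C8 hydroxyl closes the lactol by 5-exo-trig addition, and MnO2 oxidises the allylic lactol to the α-methylene-γ-butyrolactone, whose trans fusion is already fixed by C7 and C8.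

**Step 23**
Reactants: 36 tris-silylated lactone
Product: 37 target CNP0131216.1, (4E,6R,7S,8R,10S)-15-hydroxy-6-[(Z)-4-hydroxy-2-(hydroxymethyl)but-2-enoyloxy]germacra-4,11(13)-dien-12,8-olide
Conditions: HF·pyridine, pyridine, THF, 0 °C → rt
Reagents that add atoms: none
Why: Buffered HF·pyridine cleaves primary tert-butyldiphenylsilyl ethers without base, which should spare the α-methylene lactone and avoid acyl transfer from O6 to the liberated side-chain hydroxyl.

**Compound list**
1 | (S)-citronellal, (3S)-3,7-dimethyloct-6-enal | O=CC[C@@H](C)CCC=C(C)C | starting material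
2 | tert-butyldimethyl(prop-2-yn-1-yloxy)silane | C#CCO[Si](C)(C)C(C)(C)C | starting material
3 | lithium acetylide of 2 (formed in the flask) | [Li]C#CCO[Si](C)(C)C(C)(C)C | intermediate
4 | (6S)-1-(tert-butyldimethylsilyloxy)-6,10-dimethylundec-9-en-2-yn-4-ol, both C8 epimers | CC(C)(C)[Si](C)(C)OCC#CC(O)C[C@@H](C)CCC=C(C)C | intermediate
5 | (6S)-1-(tert-butyldimethylsilyloxy)-6,10-dimethylundec-9-en-2-yn-4-one | CC(C)(C)[Si](C)(C)OCC#CC(=O)C[C@@H](C)CCC=C(C)C | intermediate
6 | (4R,6S)-1-(tert-butyldimethylsilyloxy)-6,10-dimethylundec-9-en-2-yn-4-ol | CC(C)(C)[Si](C)(C)OCC#C[C@H](O)C[C@@H](C)CCC=C(C)C | intermediate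
7 | cyclic sodium alkenylalanate from 6 (ring O8–Al–C11=C7–C8, two 2-methoxyethoxy groups on Al; formed in the flask) | [Na+].COCCO[Al-]1(OCCOC)O[C@H](C[C@@H](C)CCC=C(C)C)C=C1CO[Si](C)(C)C(C)(C)C | intermediate
8 | (2Z,4R,6S)-1-(tert-butyldimethylsilyloxy)-2-iodo-6,10-dimethylundeca-2,9-dien-4-ol | CC(C)(C)[Si](C)(C)OC/C(I)=C/[C@H](O)C[C@@H](C)CCC=C(C)C | intermediate
9 | tert-butyl{[(2Z,4R,6S)-2-iodo-6,10-dimethyl-4-(triethylsilyloxy)undeca-2,9-dien-1-yl]oxy}dimethylsilane | CC(C)(C)[Si](C)(C)OC/C(I)=C/[C@H](O[Si](CC)(CC)CC)C[C@@H](C)CCC=C(C)C | intermediate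
10 | (4S,6R,7Z)-9-(tert-butyldimethylsilyloxy)-8-iodo-4-methyl-6-(triethylsilyloxy)non-7-enal (formed in the flask) | CC(C)(C)[Si](C)(C)OC/C(I)=C/[C@H](O[Si](CC)(CC)CC)C[C@@H](C)CCC=O | intermediate
11 | (4S,6R,7Z)-9-(tert-butyldimethylsilyloxy)-8-iodo-4-methyl-6-(triethylsilyloxy)non-7-en-1-ol | CC(C)(C)[Si](C)(C)OC/C(I)=C/[C@H](O[Si](CC)(CC)CC)C[C@@H](C)CCCO | intermediate
12 | tert-butyl{[(2Z,4R,6S)-2,9-diiodo-6-methyl-4-(triethylsilyloxy)non-2-en-1-yl]oxy}dimethylsilane | CC(C)(C)[Si](C)(C)OC/C(I)=C/[C@H](O[Si](CC)(CC)CC)C[C@@H](C)CCCI | intermediate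
13 | trimethyl phosphonoacetate | COC(=O)CP(=O)(OC)OC | starting material
14 | methyl (6S,8R,9Z)-11-(tert-butyldimethylsilyloxy)-2-(dimethoxyphosphoryl)-10-iodo-6-methyl-8-(triethylsilyloxy)undec-9-enoate, both C4 epimers | CC(C)(C)[Si](C)(C)OC/C(I)=C/[C@H](O[Si](CC)(CC)CC)C[C@@H](C)CCCC(C(=O)OC)P(=O)(OC)OC | intermediate
15 | 2-[(4-methoxybenzyl)oxy]acetaldehyde | O=CCOCc1ccc(OC)cc1 | starting material
16 | methyl (2E)-2-[(4S,6R,7Z)-9-(tert-butyldimethylsilyloxy)-8-iodo-4-methyl-6-(triethylsilyloxy)non-7-en-1-yl]-4-[(4-methoxybenzyl)oxy]but-2-enoate | CC(C)(C)[Si](C)(C)OC/C(I)=C/[C@H](O[Si](CC)(CC)CC)C[C@@H](C)CCC/C(C(=O)OC)=C\COCc1ccc(OC)cc1 | intermediate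
17 | (tributylstannyl)methanol | CCCC[Sn](CCCC)(CCCC)CO | starting material
18 | methyl (2E)-2-[(4S,6R,7E)-9-(tert-butyldimethylsilyloxy)-8-(hydroxymethyl)-4-methyl-6-(triethylsilyloxy)non-7-en-1-yl]-4-[(4-methoxybenzyl)oxy]but-2-enoate | CC(C)(C)[Si](C)(C)OC/C(CO)=C/[C@H](O[Si](CC)(CC)CC)C[C@@H](C)CCC/C(C(=O)OC)=C\COCc1ccc(OC)cc1 | intermediate
19 | methyl (2E)-2-[(4S,6R,7Z)-8-(bromomethyl)-9-(tert-butyldimethylsilyloxy)-4-methyl-6-(triethylsilyloxy)non-7-en-1-yl]-4-[(4-methoxybenzyl)oxy]but-2-enoate | CC(C)(C)[Si](C)(C)OC/C(CBr)=C/[C@H](O[Si](CC)(CC)CC)C[C@@H](C)CCC/C(C(=O)OC)=C\COCc1ccc(OC)cc1 | intermediate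
20 | methyl (2E)-2-[(4S,6R,7Z)-8-(bromomethyl)-9-(tert-butyldimethylsilyloxy)-4-methyl-6-(triethylsilyloxy)non-7-en-1-yl]-4-hydroxybut-2-enoate | CC(C)(C)[Si](C)(C)OC/C(CBr)=C/[C@H](O[Si](CC)(CC)CC)C[C@@H](C)CCC/C(C(=O)OC)=C\CO | intermediate
21 | methyl (3E,8S,10R,11E)-12-[(tert-butyldimethylsilyloxy)methyl]-8-methyl-10-(triethylsilyloxy)-1-oxacyclotrideca-3,11-diene-4-carboxylate (thirteen-membered C6–O–C13 ether) | O1C/C(CO[Si](C)(C)C(C)(C)C)=C\[C@H](O[Si](CC)(CC)CC)C[C@@H](C)CCC/C(C(=O)OC)=C\C1 | intermediate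
22 | lithium dienolate of 21 (C6=C5–C4=C(OMe)OLi; formed in the flask) | O1C/C(CO[Si](C)(C)C(C)(C)C)=C\[C@H](O[Si](CC)(CC)CC)C[C@@H](C)CCCC(=C(OC)O[Li])C=C1 | intermediate
23 | methyl (1E,3R,4R,5R,7S)-4-[3-(tert-butyldimethylsilyloxy)prop-1-en-2-yl]-3-hydroxy-7-methyl-5-(triethylsilyloxy)cyclodec-1-ene-1-carboxylate | C=C(CO[Si](C)(C)C(C)(C)C)[C@H]1[C@H](O[Si](CC)(CC)CC)C[C@@H](C)CCC/C(C(=O)OC)=C\[C@H]1O | intermediate
24 | (4E,6R,7R,8R,10S)-12-(tert-butyldimethylsilyloxy)-8-(triethylsilyloxy)germacra-4,11(13)-diene-6,15-diol | C=C(CO[Si](C)(C)C(C)(C)C)[C@H]1[C@H](O[Si](CC)(CC)CC)C[C@@H](C)CCC/C(CO)=C\[C@H]1O | intermediate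
25 | (4E,6R,7R,8R,10S)-12-(tert-butyldimethylsilyloxy)-15-(tert-butyldiphenylsilyloxy)-8-(triethylsilyloxy)germacra-4,11(13)-dien-6-ol | C=C(CO[Si](C)(C)C(C)(C)C)[C@H]1[C@H](O[Si](CC)(CC)CC)C[C@@H](C)CCC/C(CO[Si](c2ccccc2)(c2ccccc2)C(C)(C)C)=C\[C@H]1O | intermediate
26 | but-2-yne-1,4-diol | OCC#CCO | starting material
27 | cyclic sodium alkenylalanate from 26 (drawn with the second hydroxyl as its sodium alkoxide; formed in the flask) | [Na+].[Na+].COCCO[Al-]1(OCCOC)OCC=C1C[O-] | intermediate
28 | (Z)-2-iodobut-2-ene-1,4-diol | OC/C(I)=C/CO | intermediate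
29 | (Z)-1,4-bis(tert-butyldiphenylsilyloxy)-2-iodobut-2-ene | CC(C)(C)[Si](c1ccccc1)(c1ccccc1)OC/C(I)=C/CO[Si](c1ccccc1)(c1ccccc1)C(C)(C)C | intermediate
30 | (Z)-4-(tert-butyldiphenylsilyloxy)-2-[(tert-butyldiphenylsilyloxy)methyl]but-2-enoic acid | OC(=O)/C(=C\CO[Si](c1ccccc1)(c1ccccc1)C(C)(C)C)CO[Si](c1ccccc1)(c1ccccc1)C(C)(C)C | intermediate
31 | mixed anhydride of 30 with 2,4,6-trichlorobenzoic acid (formed in the flask) | O=C(OC(=O)/C(=C\CO[Si](c1ccccc1)(c1ccccc1)C(C)(C)C)CO[Si](c1ccccc1)(c1ccccc1)C(C)(C)C)c1c(Cl)cc(Cl)cc1Cl | intermediate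
32 | (4E,6R,7R,8R,10S)-12-(tert-butyldimethylsilyloxy)-15-(tert-butyldiphenylsilyloxy)-8-(triethylsilyloxy)germacra-4,11(13)-dien-6-yl (Z)-4-(tert-butyldiphenylsilyloxy)-2-[(tert-butyldiphenylsilyloxy)methyl]but-2-enoate | C=C(CO[Si](C)(C)C(C)(C)C)[C@H]1[C@H](O[Si](CC)(CC)CC)C[C@@H](C)CCC/C(CO[Si](c2ccccc2)(c2ccccc2)C(C)(C)C)=C\[C@H]1OC(=O)/C(=C\CO[Si](c1ccccc1)(c1ccccc1)C(C)(C)C)CO[Si](c1ccccc1)(c1ccccc1)C(C)(C)C | intermediate
33 | (4E,6R,7S,8R,10S)-15-(tert-butyldiphenylsilyloxy)-8,12-dihydroxygermacra-4,11(13)-dien-6-yl (Z)-4-(tert-butyldiphenylsilyloxy)-2-[(tert-butyldiphenylsilyloxy)methyl]but-2-enoate | C=C(CO)[C@H]1[C@H](O)C[C@@H](C)CCC/C(CO[Si](c2ccccc2)(c2ccccc2)C(C)(C)C)=C\[C@H]1OC(=O)/C(=C\CO[Si](c1ccccc1)(c1ccccc1)C(C)(C)C)CO[Si](c1ccccc1)(c1ccccc1)C(C)(C)C | intermediate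
34 | C12 aldehyde of 33 (8-hydroxy enal; formed in the flask) | C=C(C=O)[C@H]1[C@H](O)C[C@@H](C)CCC/C(CO[Si](c2ccccc2)(c2ccccc2)C(C)(C)C)=C\[C@H]1OC(=O)/C(=C\CO[Si](c1ccccc1)(c1ccccc1)C(C)(C)C)CO[Si](c1ccccc1)(c1ccccc1)C(C)(C)C | intermediate
35 | 8,12-lactol of 34 (both C12 epimers; formed in the flask) | C=C1C(O)O[C@@H]2C[C@@H](C)CCC/C(CO[Si](c3ccccc3)(c3ccccc3)C(C)(C)C)=C\[C@@H](OC(=O)/C(=C\CO[Si](c3ccccc3)(c3ccccc3)C(C)(C)C)CO[Si](c3ccccc3)(c3ccccc3)C(C)(C)C)[C@@H]12 | intermediate
36 | (4E,6R,7S,8R,10S)-15-(tert-butyldiphenylsilyloxy)-6-{(Z)-4-(tert-butyldiphenylsilyloxy)-2-[(tert-butyldiphenylsilyloxy)methyl]but-2-enoyloxy}germacra-4,11(13)-dien-12,8-olide | C=C1C(=O)O[C@@H]2C[C@@H](C)CCC/C(CO[Si](c3ccccc3)(c3ccccc3)C(C)(C)C)=C\[C@@H](OC(=O)/C(=C\CO[Si](c3ccccc3)(c3ccccc3)C(C)(C)C)CO[Si](c3ccccc3)(c3ccccc3)C(C)(C)C)[C@@H]12 | intermediate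
37 | CNP0131216.1, (4E,6R,7S,8R,10S)-15-hydroxy-6-[(Z)-4-hydroxy-2-(hydroxymethyl)but-2-enoyloxy]germacra-4,11(13)-dien-12,8-olide | C=C1C(=O)O[C@@H]2C[C@@H](C)CCC/C(CO)=C\[C@@H](OC(=O)/C(=C\CO)CO)[C@@H]12 | target

**Step count and risks**
Total step count: 23. Longest linear sequence: 20 steps (steps 1–16 and 20–23); the side-chain acid takes steps 17–19.

Steps most likely to fail:

1. Step 14 (the step carrying the label). The lithium dienolate may not rearrange at its γ-carbon before it equilibrates about C4–C5 or passes the triethylsilyl group from O8 to the new O6 alkoxide. It may also simply be re-protonated at C4 on work-up to a deconjugated enol ether. The fallback uses known chemistry, sets out from 21 and returns at 25. Reduction of the ester of 21 with i-Bu2AlH should give the macrocyclic allylic alcohol F1. Silylation with t-BuPh2SiCl should give the bis-allylic ether F2. Treatment of F2 with n-BuLi in THF at −78 °C should bring about the classical [2,3]-Wittig ring contraction of a thirteen-membered bis-allylic ether through the C6 allyllithium and give 25 directly, so that steps 15 and 16 fall away.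

2. Step 13. Intermolecular O-alkylation to oligomers, loss of HBr from the allylic bromide or base-induced isomerisation of the γ-alkoxy enoate may outrun closure of the thirteen-membered ring. The fallback sets out from 14 and returns at 21; it makes the ether C–O bond first and closes the ring at C4=C5 instead. Stille coupling of 14 with 17 should give the hydroxymethyl phosphonate F3. O-Allylation with allyl bromide and Ag2O (no free alkoxide, hence no silyl migration) should give the allyl ether F4. Cleavage of the monosubstituted alkene with OsO4/NaIO4 should give the aldehyde F5. An intramolecular Horner–Wadsworth–Emmons olefination with LiCl and i-Pr2NEt at high dilution should then close the ring to 21, the usual preference for the ester trans to C6 coinciding with the less strained ring geometry.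

3. Step 20. Acylation of the hindered C6 hydroxyl may be slower than Z-to-E isomerisation of the activated acid. The fallback sets out from 25 and returns at 32; it builds the side chain on the ester. Carboxylation of lithiated tert-butyldiphenyl(prop-2-yn-1-yloxy)silane should give 4-(tert-butyldiphenylsilyloxy)but-2-ynoic acid F6. Carbodiimide esterification (DCC, catalytic DMAP) with 25 should give the ynoate F7. syn-Hydroalumination with i-Bu2AlH and N-methylmorpholine N-oxide, followed by trapping of the α-alumino enoate with formaldehyde, should give the (Z)-α-hydroxymethyl enoate F8. Silylation of F8 with t-BuPh2SiCl should give 32.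

**Further compounds**
F1 | step 14 | thirteen-membered ether with C15 hydroxymethyl group (reduced 21) | O1C/C(CO[Si](C)(C)C(C)(C)C)=C\[C@H](O[Si](CC)(CC)CC)C[C@@H](C)CCC/C(CO)=C\C1
F2 | step 14 | C15 tert-butyldiphenylsilyl ether of F1 | O1C/C(CO[Si](C)(C)C(C)(C)C)=C\[C@H](O[Si](CC)(CC)CC)C[C@@H](C)CCC/C(CO[Si](c2ccccc2)(c2ccccc2)C(C)(C)C)=C\C1
F3 | step 13 | methyl (6S,8R,9E)-11-(tert-butyldimethylsilyloxy)-2-(dimethoxyphosphoryl)-10-(hydroxymethyl)-6-methyl-8-(triethylsilyloxy)undec-9-enoate | CC(C)(C)[Si](C)(C)OC/C(CO)=C/[C@H](O[Si](CC)(CC)CC)C[C@@H](C)CCCC(C(=O)OC)P(=O)(OC)OC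
F4 | step 13 | C13 allyl ether of F3 | CC(C)(C)[Si](C)(C)OC/C(COCC=C)=C/[C@H](O[Si](CC)(CC)CC)C[C@@H](C)CCCC(C(=O)OC)P(=O)(OC)OC
F5 | step 13 | C13 2-oxoethyl ether of F3 (C5 aldehyde) | CC(C)(C)[Si](C)(C)OC/C(COCC=O)=C/[C@H](O[Si](CC)(CC)CC)C[C@@H](C)CCCC(C(=O)OC)P(=O)(OC)OC
F6 | step 20 | 4-(tert-butyldiphenylsilyloxy)but-2-ynoic acid | CC(C)(C)[Si](c1ccccc1)(c1ccccc1)OCC#CC(=O)O
F7 | step 20 | C6 4-(tert-butyldiphenylsilyloxy)but-2-ynoate of 25 | C=C(CO[Si](C)(C)C(C)(C)C)[C@H]1[C@H](O[Si](CC)(CC)CC)C[C@@H](C)CCC/C(CO[Si](c2ccccc2)(c2ccccc2)C(C)(C)C)=C\[C@H]1OC(=O)C#CCO[Si](c1ccccc1)(c1ccccc1)C(C)(C)C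
F8 | step 20 | C6 (Z)-4-(tert-butyldiphenylsilyloxy)-2-(hydroxymethyl)but-2-enoate of 25 | C=C(CO[Si](C)(C)C(C)(C)C)[C@H]1[C@H](O[Si](CC)(CC)CC)C[C@@H](C)CCC/C(CO[Si](c2ccccc2)(c2ccccc2)C(C)(C)C)=C\[C@H]1OC(=O)/C(=C\CO[Si](c1ccccc1)(c1ccccc1)C(C)(C)C)CO
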